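**An impossible stall.** A slowing by 12.0 could not come from the dawn run's reagents as I first counted them. Target rose 12 % in the first 2.00 h but 1 percentage point in the last 2.00 h, a ratio read through a scatter of 1.5 points. If the rate follows each reagent and target is their one use, 0.0100 M of target leaves starting material at 80.0 % and coupling partner at 81.8 %. Those two slow the rate by a factor of 1.53, so a factor of about 7.85 stayed unexplained.

**A shared reagent.** I guessed that second substrate draws on the same coupling partner, the limiting reagent, so that the rate dies as partner drains and the end of the run is simply the partner's balance. In dawn, each part of partner that reached target was then matched by 4.50 parts taken elsewhere. Dividing by the charge ratio of second substrate to starting material gives a selectivity factor, the ratio of the speeds at which equal amounts of second substrate and starting material take partner, of 1.87, a value read through the scatter of the last reading.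

the same everywhere: starting material 0.050 M; free catalyst 4.1 mM; impurity 1.4 mM

| charge | coupling partner | second substrate | temperature | remark | time |
|---|---|---|---|---|---|
| dawn | 0.055 M | 0.12 M | 110 °C | run made earlier |  |
| west | 0.0550 M | 0.250 M | 110 °C |  | 30 h |
| south-east | 0.0550 M | 0.250 M | 80 °C |  | 30 h |

dawn run (percent of the starting material charged)

| time / h | target / % |
|---|---|
| 0.833 | 5 |
| 2.00 | 12 |
| 4.00 | 19 |
| 6.00 | 20 |

(each reading ± 1.5 percentage points)

- a reading or a percentage of target counts all its forms, free or not
- the earlier runs do not show what temperature does; that part of a forecast is a guess

- the best flask by amount of target, in percent of the starting material charged; "all alike" if 1.5 percentage points covers them all (west / south-east / all alike)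
- amount of target at the end, in percent of the starting material charged, west
- amount of target at the end, in percent of the starting material charged, south-east

**My reckoning.** West has twice the second substrate of dawn, so the factor shares out 10.6 % of the starting material as target. Temperature being unseen, I guessed the same for south-east, so I called them alike.

**The forecast.** It also said all alike, but with figures higher than mine, 29 % for west and 28 % for south-east, holding that “the catalyst has stopped working”.

**The result.** West gave 6.58 % and south-east gave 15.8 %, so south-east stood higher. West also held 8.72 % as isomer of the product at 30.0 h. My 10.6 % counted everything sent down the target route, and west's target and isomer together come to 15.3 %, more than my figure.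

    starting material + coupling partner + free catalyst → free catalyst + target (k = 0.0644 M⁻² s⁻¹, Ea = 36.0 kJ mol⁻¹)
    second substrate + coupling partner + free catalyst → free catalyst + second product (k = 0.0642 M⁻² s⁻¹, Ea = 44.0 kJ mol⁻¹)
    free catalyst + impurity → spent catalyst (k = 0.562 M⁻¹ s⁻¹, Ea = 73.0 kJ mol⁻¹)
    target + free catalyst ⇌ isomer of the product + free catalyst, rate k4*[free catalyst]*[target] forward; the back reaction follows from the equilibrium constant (K = 5.47, k = 7.97 × 10⁻⁴ M⁻¹ s⁻¹, Ea = 73.0 kJ mol⁻¹, ΔH = −13.0 kJ mol⁻¹)
    starting material + target ⇌ idle adduct, settled at all times (K = 16.0 M⁻¹, ΔH = −20.0 kJ mol⁻¹)
    (constants at 80 °C)

**A richer flask.** With 0.22 M of coupling partner in the west recipe, the same factor, reckoned on the charges as they stood at the start, shares out 42.4 % of the starting material. The computed flask holds 24.8 % as target and 38.7 % as isomer of the product, with 33.2 % of the starting material left.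

Readings and results are calculated for substances that don't exist.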